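The route is built on disconnecting ring B between C8 and C9, the adjacent oxidised carbons of the cyclohexenone (C8 ketone, C9 acetoxy carbinol), which are the retron of a 1,2-diol. One SmI2 pinacol coupling of a dialdehyde forms C8–C9, closes ring B onto the existing spiro carbon C5 and delivers both carbinols as a cis-diol. The precursor is a ring A cyclopentane (C1 silyl ether, C3 isopropenyl from (R)-limonene) whose quaternary C5 carries a Z enal arm C6(Me)=C7–C8HO, made by methylcuprate addition to an ynoate, and a C10(Me)–C9HO arm whose stereocentre is taken from (R)-lactate.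

Key step: step 16

Remark: atom numbers follow the target in every compound (ring A = C1–C4 plus spiro C5; ring B = C5–C10; C1 bears the ester oxygen, C3 the isopropenyl group, C6 and C10 the methyl groups).
Remark: C10 is taken from the chiral pool and joined to C5 by SN2 alkylation, because conjugate addition of a ring A β-keto ester to (E)-1-nitropropene is expected, from the usual synclinal transition-state model, to give the C10 epimer.

Step 1
Reactants: 1 (R)-limonene
Product: 3 methyl (3R)-6-oxo-3-(prop-1-en-2-yl)heptanoate, via methoxy hydroperoxide 2 (not isolated)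
Conditions: O3, NaHCO3, CH2Cl2/MeOH, −78 °C; then Ac2O, Et3N, 0 °C → rt
Reagents that add atoms: ozone, [O-][O+]=O; methanol, CO
Why: Unsymmetrical ozonolysis: ozone should attack the electron-richer trisubstituted ring alkene before the isopropenyl group, methanol traps the carbonyl oxide at the less substituted carbon and Ac2O/Et3N dehydrates the α-methoxy hydroperoxide to the methyl ester, the C3 stereocentre being untouched.

Step 2
Reactants: 3 methyl (3R)-6-oxo-3-(prop-1-en-2-yl)heptanoate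
Product: 4 (3R)-3-(prop-1-en-2-yl)hexanedioic acid
Conditions: NaOBr (from Br2 and aq. NaOH), 1,4-dioxane, 0 °C → rt; then aq. HCl
Reagents that add atoms: sodium hydroxide, [Na+].[OH-]
Why: Haloform reaction: tribromination of the methyl ketone and hydroxide cleavage remove one carbon and leave the carboxylate while the ester is saponified, and the alkene should survive because cold alkaline hypobromite contains no free Br2.

Step 3
Reactants: 4 (3R)-3-(prop-1-en-2-yl)hexanedioic acid
Product: 5 dimethyl (3R)-3-(prop-1-en-2-yl)hexanedioate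
Conditions: MeI, K2CO3, DMF, rt
Reagents that add atoms: iodomethane, CI
Why: Carboxylate O-alkylation (SN2) under non-acidic conditions spares the acid-sensitive isopropenyl group.

Step 4
Reactants: 5 dimethyl (3R)-3-(prop-1-en-2-yl)hexanedioate
Product: 6 methyl (4R)-2-oxo-4-(prop-1-en-2-yl)cyclopentane-1-carboxylate
Conditions: NaH, MeOH (cat.), THF, 65 °C; AcOH
Reagents that add atoms: none
Why: Dieckmann condensation under equilibrating conditions should favour the β-keto ester enolate whose ester-bearing carbon (C5) lies away from the branched C3, and C5 stays enolisable until step 6.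

Step 5
Reactants: 7 methyl (R)-lactate
Product: 8 methyl (2R)-2-[(trifluoromethanesulfonyl)oxy]propanoate
Conditions: Tf2O, 2,6-lutidine, CH2Cl2, −78 → 0 °C
Reagents that add atoms: trifluoromethanesulfonic anhydride, O=S(=O)(OS(=O)(=O)C(F)(F)F)C(F)(F)F
Why: O-sulfonylation of the secondary alcohol proceeds with retention at carbon and gives the activated α-triflyloxy ester, to be used fresh.

Step 6
Reactants: 6 methyl (4R)-2-oxo-4-(prop-1-en-2-yl)cyclopentane-1-carboxylate; 8 methyl (2R)-2-[(trifluoromethanesulfonyl)oxy]propanoate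
Product: 9 methyl (1R,4R)-1-[(2R)-1-methoxy-1-oxopropan-2-yl]-2-oxo-4-(prop-1-en-2-yl)cyclopentane-1-carboxylate
Conditions: NaH, THF, 0 °C; then 8, −40 °C → rt
Reagents that add atoms: none
Why: C-alkylation of the soft β-keto ester enolate by the α-triflyloxy ester is an SN2 displacement with inversion, so C10 should come out R from the R triflate, and the electrophile is expected to enter C5 on the face opposite the C3 isopropenyl group, a minor C5 epimer being removable by chromatography.

Step 7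
Reactants: 9 methyl (1R,4R)-1-[(2R)-1-methoxy-1-oxopropan-2-yl]-2-oxo-4-(prop-1-en-2-yl)cyclopentane-1-carboxylate
Product: 11 methyl (3R,3aR,5R,6aS)-3-methyl-2-oxo-5-(prop-1-en-2-yl)hexahydro-2H-cyclopenta[b]furan-3a(3H)-carboxylate, via hydroxy diester 10 (not isolated)
Conditions: Zn(BH4)2, Et2O, −20 → 0 °C; aq. NH4Cl; then PPTS (cat.), PhMe, 50 °C
Reagents that add atoms: none
Why: Chelation-controlled hydride reduction: zinc bridges the C1 ketone and the C6 ester carbonyl, hydride should arrive on the face opposite the bulky C10 arm, and the C1 hydroxyl formed cis to that arm closes the γ-lactone with the C9 ester, which also tells the two esters apart.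

Step 8
Reactants: 11 methyl (3R,3aR,5R,6aS)-3-methyl-2-oxo-5-(prop-1-en-2-yl)hexahydro-2H-cyclopenta[b]furan-3a(3H)-carboxylate
Product: 14 (4R,5R,6S,8R)-6-hydroxy-4-methyl-8-(prop-1-en-2-yl)-2-oxaspiro[4.4]nonan-1-one, via lactol 12 (not isolated), via diol ester 13 (not isolated)
Conditions: i-Bu2AlH (1.1 equiv), CH2Cl2, −78 °C; MeOH, then NaBH4, −20 → 0 °C; aq. NH4Cl; then PPTS (cat.), PhMe, 50 °C
Reagents that add atoms: none
Why: Stepwise hydride reduction and translactonisation: the γ-lactone should be reduced to the lactol at −78 °C well before the shielded methyl ester on quaternary C5, NaBH4 then reduces only the aldehyde form of the lactol, and the freed primary C9 alcohol lactonises onto the C6 ester, leaving C1–OH as the only free hydroxyl and C10 no longer next to a carbonyl.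

Step 9
Reactants: 14 (4R,5R,6S,8R)-6-hydroxy-4-methyl-8-(prop-1-en-2-yl)-2-oxaspiro[4.4]nonan-1-one
Product: 15 (4R,5R,6S,8R)-6-[(tert-butyldimethylsilyl)oxy]-4-methyl-8-(prop-1-en-2-yl)-2-oxaspiro[4.4]nonan-1-one
Conditions: TBSOTf, 2,6-lutidine, CH2Cl2, 0 °C
Reagents that add atoms: tert-butyldimethylsilyl trifluoromethanesulfonate, CC(C)(C)[Si](C)(C)OS(=O)(=O)C(F)(F)F
Why: Silylation with the silyl triflate is the standard way to protect a hindered secondary alcohol.

Step 10
Reactants: 15 (4R,5R,6S,8R)-6-[(tert-butyldimethylsilyl)oxy]-4-methyl-8-(prop-1-en-2-yl)-2-oxaspiro[4.4]nonan-1-one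
Product: 16 (4R,5R,6S,8R)-6-[(tert-butyldimethylsilyl)oxy]-4-methyl-8-(prop-1-en-2-yl)-2-oxaspiro[4.4]nonan-1-ol
Conditions: i-Bu2AlH (1.2 equiv), CH2Cl2, −78 °C
Reagents that add atoms: none
Why: Partial hydride reduction of a lactone at low temperature stops at the aluminium hemiacetal, which gives C6 at the aldehyde oxidation level as the lactol.

Step 11
Reactants: 16 (4R,5R,6S,8R)-6-[(tert-butyldimethylsilyl)oxy]-4-methyl-8-(prop-1-en-2-yl)-2-oxaspiro[4.4]nonan-1-ol
Product: 17 (2R)-2-[(1S,2S,4R)-2-[(tert-butyldimethylsilyl)oxy]-1-ethynyl-4-(prop-1-en-2-yl)cyclopentyl]propan-1-ol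
Conditions: dimethyl (1-diazo-2-oxopropyl)phosphonate, K2CO3, MeOH, rt → 40 °C
Reagents that add atoms: dimethyl (1-diazo-2-oxopropyl)phosphonate, COP(=O)(OC)C(=[N+]=[N-])C(C)=O
Why: Seyferth–Gilbert homologation in its Ohira–Bestmann form converts the open hydroxy aldehyde form of the lactol, which has no α-hydrogen, into the terminal alkyne under mild carbonate conditions and frees the C9 alcohol.

Step 12
Reactants: 17 (2R)-2-[(1S,2S,4R)-2-[(tert-butyldimethylsilyl)oxy]-1-ethynyl-4-(prop-1-en-2-yl)cyclopentyl]propan-1-ol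
Product: 18 methyl 3-[(1S,2S,4R)-2-[(tert-butyldimethylsilyl)oxy]-1-[(2R)-1-[(methoxycarbonyl)oxy]propan-2-yl]-4-(prop-1-en-2-yl)cyclopentyl]prop-2-ynoate
Conditions: n-BuLi (2.1 equiv), THF, −78 °C; then ClCO2Me (2.5 equiv), −78 → 0 °C
Reagents that add atoms: methyl chloroformate, COC(Cl)=O
Why: Double deprotonation followed by acylation gives the ynoate (acetylide C-acylation, C8) and at the same time protects the C9 alcohol as its methyl carbonate.

Step 13
Reactants: 18 methyl 3-[(1S,2S,4R)-2-[(tert-butyldimethylsilyl)oxy]-1-[(2R)-1-[(methoxycarbonyl)oxy]propan-2-yl]-4-(prop-1-en-2-yl)cyclopentyl]prop-2-ynoate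
Product: 19 methyl (2Z)-3-[(1S,2S,4R)-2-[(tert-butyldimethylsilyl)oxy]-1-[(2R)-1-[(methoxycarbonyl)oxy]propan-2-yl]-4-(prop-1-en-2-yl)cyclopentyl]but-2-enoate
Conditions: Me2CuLi (from CuI and MeLi), THF, −78 °C; MeOH then aq. NH4Cl at −78 °C
Reagents that add atoms: lithium dimethylcuprate, [Li+].C[Cu-]C
Why: Conjugate addition of the cuprate to the ynoate is a syn carbocupration, and protonation at −78 °C with retention leaves the new methyl and H cis, hence C5 and the ester cis (Z), the geometry ring B needs.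

Step 14
Reactants: 19 methyl (2Z)-3-[(1S,2S,4R)-2-[(tert-butyldimethylsilyl)oxy]-1-[(2R)-1-[(methoxycarbonyl)oxy]propan-2-yl]-4-(prop-1-en-2-yl)cyclopentyl]but-2-enoate
Product: 20 (2Z)-3-[(1S,2S,4R)-2-[(tert-butyldimethylsilyl)oxy]-1-[(2R)-1-hydroxypropan-2-yl]-4-(prop-1-en-2-yl)cyclopentyl]but-2-en-1-ol
Conditions: i-Bu2AlH (6 equiv), CH2Cl2, −78 → 0 °C
Reagents that add atoms: none
Why: Hydride 1,2-reduction of the enoate gives the Z allylic alcohol and the same reagent cleaves the carbonate, so both primary alcohols are freed in one operation.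

Step 15
Reactants: 20 (2Z)-3-[(1S,2S,4R)-2-[(tert-butyldimethylsilyl)oxy]-1-[(2R)-1-hydroxypropan-2-yl]-4-(prop-1-en-2-yl)cyclopentyl]but-2-en-1-ol
Product: 21 (2Z)-3-[(1S,2S,4R)-2-[(tert-butyldimethylsilyl)oxy]-1-[(2R)-1-oxopropan-2-yl]-4-(prop-1-en-2-yl)cyclopentyl]but-2-enal
Conditions: Dess–Martin periodinane (2.6 equiv), NaHCO3, CH2Cl2, 0 °C; used crude at once
Reagents that add atoms: none
Why: Buffered Dess–Martin oxidation of both primary alcohols is near neutral, which should avoid Z to E isomerisation of the enal and epimerisation at C10.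

Step 16
Reactants: 21 (2Z)-3-[(1S,2S,4R)-2-[(tert-butyldimethylsilyl)oxy]-1-[(2R)-1-oxopropan-2-yl]-4-(prop-1-en-2-yl)cyclopentyl]but-2-enal
Product: 22 (1S,3R,5S,8R,9S,10R)-1-[(tert-butyldimethylsilyl)oxy]-6,10-dimethyl-3-(prop-1-en-2-yl)spiro[4.5]dec-6-ene-8,9-diol
Conditions: SmI2 (2.5 equiv, 0.1 M in THF), t-BuOH (2 equiv), THF, high dilution, −78 → −20 °C; aq. NH4Cl
Reagents that add atoms: none
Why: SmI2 (divalent samarium) should transfer one electron to the more easily reduced enal to give an O-bound allylic ketyl, which joins C8 to the samarium-activated C9 aldehyde carbon, a second electron completing the samarium diolate. The closest known reaction type is the SmI2-mediated intramolecular pinacol coupling of 1,6-dialdehydes to cis-cyclohexane-1,2-diols. Ring B closes in a 6-exo-trig mode, and bonding through the γ-carbon C6 is excluded because it would make a cyclobutane at a fully substituted carbon. The cis relation of the C8 and C9 hydroxyls is set by chelation of both oxygens to one trivalent samarium centre, and C9 should form with its oxygen trans to the C10 methyl because, in a chair-like transition state with that methyl equatorial, the C9 oxygen avoids a 1,3-diaxial contact with the axial ring A carbon on C5. The step needs carbonyl–carbonyl coupling in preference to conjugate reduction or dimerisation, which the Z geometry of C6=C7 and the quaternary C5 (holding the two formyl groups close), high dilution, low temperature and the absence of HMPA should secure.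

Step 17
Reactants: 22 (1S,3R,5S,8R,9S,10R)-1-[(tert-butyldimethylsilyl)oxy]-6,10-dimethyl-3-(prop-1-en-2-yl)spiro[4.5]dec-6-ene-8,9-diol
Product: 23 (1S,3R,5S,9S,10R)-1-[(tert-butyldimethylsilyl)oxy]-9-hydroxy-6,10-dimethyl-3-(prop-1-en-2-yl)spiro[4.5]dec-6-en-8-one
Conditions: activated MnO2, CH2Cl2, rt
Reagents that add atoms: none
Why: Allylic oxidation with MnO2 is selective for the allylic C8 carbinol, so the saturated C9 carbinol should be retained and the C8 stereocentre is deliberately erased.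

Step 18
Reactants: 23 (1S,3R,5S,9S,10R)-1-[(tert-butyldimethylsilyl)oxy]-9-hydroxy-6,10-dimethyl-3-(prop-1-en-2-yl)spiro[4.5]dec-6-en-8-one
Product: 24 (1S,3R,5S,9S,10R)-1-[(tert-butyldimethylsilyl)oxy]-6,10-dimethyl-8-oxo-3-(prop-1-en-2-yl)spiro[4.5]dec-6-en-9-yl acetate
Conditions: Ac2O, pyridine, DMAP (cat.), CH2Cl2, 0 °C → rt
Reagents that add atoms: acetic anhydride, CC(=O)OC(C)=O
Why: DMAP-catalysed acetylation of the remaining secondary alcohol; C9 is now α to the ketone, so any C9 epimer could be equilibrated with DBU to the trans 9-acetoxy-10-methyl arrangement of the target.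

Step 19
Reactants: 24 (1S,3R,5S,9S,10R)-1-[(tert-butyldimethylsilyl)oxy]-6,10-dimethyl-8-oxo-3-(prop-1-en-2-yl)spiro[4.5]dec-6-en-9-yl acetate
Product: 25 (1S,3R,5S,9S,10R)-1-hydroxy-6,10-dimethyl-8-oxo-3-(prop-1-en-2-yl)spiro[4.5]dec-6-en-9-yl acetate
Conditions: HF·pyridine, pyridine, THF, 0 °C → rt
Reagents that add atoms: none
Why: Fluoride desilylation under mildly acidic conditions should spare the base-sensitive α-acetoxy enone and the isopropenyl group.

Step 20
Reactants: 25 (1S,3R,5S,9S,10R)-1-hydroxy-6,10-dimethyl-8-oxo-3-(prop-1-en-2-yl)spiro[4.5]dec-6-en-9-yl acetate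
Product: 26 (1S,3R,5S,9S,10R)-9-acetoxy-6,10-dimethyl-8-oxo-3-(prop-1-en-2-yl)spiro[4.5]dec-6-en-1-yl 3-methylbut-2-enoate
Conditions: 3-methylbut-2-enoyl chloride, pyridine, DMAP (cat.), CH2Cl2, 0 °C → rt
Reagents that add atoms: 3-methylbut-2-enoyl chloride, CC(C)=CC(Cl)=O
Why: Esterification of the C1 alcohol with the acyl chloride under nucleophilic catalysis, pyridine being a weak enough base to limit deconjugation of the senecioyl unit; no stereocentre is touched.

Compound list
1 | (R)-limonene, (4R)-1-methyl-4-(prop-1-en-2-yl)cyclohex-1-ene | CC1=CC[C@@H](CC1)C(C)=C | starting material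
2 | (5R)-7-hydroperoxy-7-methoxy-5-(prop-1-en-2-yl)heptan-2-one (methoxy hydroperoxide, C7 epimers, not isolated) | COC(OO)C[C@@H](CCC(C)=O)C(C)=C | intermediate
3 | methyl (3R)-6-oxo-3-(prop-1-en-2-yl)heptanoate | COC(=O)C[C@@H](CCC(C)=O)C(C)=C | intermediate
4 | (3R)-3-(prop-1-en-2-yl)hexanedioic acid | OC(=O)C[C@@H](CCC(O)=O)C(C)=C | intermediate
5 | dimethyl (3R)-3-(prop-1-en-2-yl)hexanedioate | COC(=O)C[C@@H](CCC(=O)OC)C(C)=C | intermediate
6 | methyl (4R)-2-oxo-4-(prop-1-en-2-yl)cyclopentane-1-carboxylate (C5 epimers and enol) | C=C(C)[C@H]1CC(=O)C(C1)C(=O)OC | intermediate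
7 | methyl (R)-lactate, methyl (2R)-2-hydroxypropanoate | C[C@@H](O)C(=O)OC | starting material
8 | methyl (2R)-2-[(trifluoromethanesulfonyl)oxy]propanoate | C[C@@H](OS(=O)(=O)C(F)(F)F)C(=O)OC | intermediate
9 | methyl (1R,4R)-1-[(2R)-1-methoxy-1-oxopropan-2-yl]-2-oxo-4-(prop-1-en-2-yl)cyclopentane-1-carboxylate (C10 arm trans to isopropenyl) | C=C(C)[C@H]1CC(=O)[C@]([C@@H](C)C(=O)OC)(C1)C(=O)OC | intermediate
10 | methyl (1R,2S,4R)-2-hydroxy-1-[(2R)-1-methoxy-1-oxopropan-2-yl]-4-(prop-1-en-2-yl)cyclopentane-1-carboxylate (hydroxy diester, C1–OH cis to the C10 arm, not isolated) | C=C(C)[C@H]1C[C@H](O)[C@]([C@@H](C)C(=O)OC)(C1)C(=O)OC | intermediate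
11 | methyl (3R,3aR,5R,6aS)-3-methyl-2-oxo-5-(prop-1-en-2-yl)hexahydro-2H-cyclopenta[b]furan-3a(3H)-carboxylate (cis-fused γ-lactone from C1–O to C9; C10 methyl on the concave face) | C=C(C)[C@H]1C[C@@H]2OC(=O)[C@H](C)[C@@]2(C1)C(=O)OC | intermediate
12 | methyl (3R,3aR,5R,6aS)-2-hydroxy-3-methyl-5-(prop-1-en-2-yl)hexahydro-2H-cyclopenta[b]furan-3a(3H)-carboxylate (lactol, anomers, not isolated) | C=C(C)[C@H]1C[C@@H]2OC(O)[C@H](C)[C@@]2(C1)C(=O)OC | intermediate
13 | methyl (1R,2S,4R)-2-hydroxy-1-[(2R)-1-hydroxypropan-2-yl]-4-(prop-1-en-2-yl)cyclopentane-1-carboxylate (diol ester, not isolated) | C=C(C)[C@H]1C[C@H](O)[C@]([C@@H](C)CO)(C1)C(=O)OC | intermediate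
14 | (4R,5R,6S,8R)-6-hydroxy-4-methyl-8-(prop-1-en-2-yl)-2-oxaspiro[4.4]nonan-1-one (spiro γ-lactone from the C6 carboxyl to the C9 oxygen) | C=C(C)[C@H]1C[C@H](O)[C@]2(C1)C(=O)OC[C@@H]2C | intermediate
15 | (4R,5R,6S,8R)-6-[(tert-butyldimethylsilyl)oxy]-4-methyl-8-(prop-1-en-2-yl)-2-oxaspiro[4.4]nonan-1-one | C=C(C)[C@H]1C[C@H](O[Si](C)(C)C(C)(C)C)[C@]2(C1)C(=O)OC[C@@H]2C | intermediate
16 | (4R,5R,6S,8R)-6-[(tert-butyldimethylsilyl)oxy]-4-methyl-8-(prop-1-en-2-yl)-2-oxaspiro[4.4]nonan-1-ol (lactol, anomers) | C=C(C)[C@H]1C[C@H](O[Si](C)(C)C(C)(C)C)[C@]2(C1)C(O)OC[C@@H]2C | intermediate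
17 | (2R)-2-[(1S,2S,4R)-2-[(tert-butyldimethylsilyl)oxy]-1-ethynyl-4-(prop-1-en-2-yl)cyclopentyl]propan-1-ol | C=C(C)[C@H]1C[C@H](O[Si](C)(C)C(C)(C)C)[C@]([C@@H](C)CO)(C1)C#C | intermediate
18 | methyl 3-[(1S,2S,4R)-2-[(tert-butyldimethylsilyl)oxy]-1-[(2R)-1-[(methoxycarbonyl)oxy]propan-2-yl]-4-(prop-1-en-2-yl)cyclopentyl]prop-2-ynoate | C=C(C)[C@H]1C[C@H](O[Si](C)(C)C(C)(C)C)[C@]([C@@H](C)COC(=O)OC)(C1)C#CC(=O)OC | intermediate
19 | methyl (2Z)-3-[(1S,2S,4R)-2-[(tert-butyldimethylsilyl)oxy]-1-[(2R)-1-[(methoxycarbonyl)oxy]propan-2-yl]-4-(prop-1-en-2-yl)cyclopentyl]but-2-enoate | C=C(C)[C@H]1C[C@H](O[Si](C)(C)C(C)(C)C)[C@]([C@@H](C)COC(=O)OC)(C1)/C(C)=C\C(=O)OC | intermediate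
20 | (2Z)-3-[(1S,2S,4R)-2-[(tert-butyldimethylsilyl)oxy]-1-[(2R)-1-hydroxypropan-2-yl]-4-(prop-1-en-2-yl)cyclopentyl]but-2-en-1-ol | C=C(C)[C@H]1C[C@H](O[Si](C)(C)C(C)(C)C)[C@]([C@@H](C)CO)(C1)/C(C)=C\CO | intermediate
21 | (2Z)-3-[(1S,2S,4R)-2-[(tert-butyldimethylsilyl)oxy]-1-[(2R)-1-oxopropan-2-yl]-4-(prop-1-en-2-yl)cyclopentyl]but-2-enal (dialdehyde, key-step precursor) | C=C(C)[C@H]1C[C@H](O[Si](C)(C)C(C)(C)C)[C@]([C@@H](C)C=O)(C1)/C(C)=C\C=O | intermediate
22 | (1S,3R,5S,8R,9S,10R)-1-[(tert-butyldimethylsilyl)oxy]-6,10-dimethyl-3-(prop-1-en-2-yl)spiro[4.5]dec-6-ene-8,9-diol (cis-diol, C9–OH trans to C10 methyl) | C=C(C)[C@H]1C[C@H](O[Si](C)(C)C(C)(C)C)[C@]2(C1)C(C)=C[C@@H](O)[C@@H](O)[C@@H]2C | intermediate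
23 | (1S,3R,5S,9S,10R)-1-[(tert-butyldimethylsilyl)oxy]-9-hydroxy-6,10-dimethyl-3-(prop-1-en-2-yl)spiro[4.5]dec-6-en-8-one | C=C(C)[C@H]1C[C@H](O[Si](C)(C)C(C)(C)C)[C@]2(C1)C(C)=CC(=O)[C@@H](O)[C@@H]2C | intermediate
24 | (1S,3R,5S,9S,10R)-1-[(tert-butyldimethylsilyl)oxy]-6,10-dimethyl-8-oxo-3-(prop-1-en-2-yl)spiro[4.5]dec-6-en-9-yl acetate | C=C(C)[C@H]1C[C@H](O[Si](C)(C)C(C)(C)C)[C@]2(C1)C(C)=CC(=O)[C@@H](OC(C)=O)[C@@H]2C | intermediate
25 | (1S,3R,5S,9S,10R)-1-hydroxy-6,10-dimethyl-8-oxo-3-(prop-1-en-2-yl)spiro[4.5]dec-6-en-9-yl acetate | C=C(C)[C@H]1C[C@H](O)[C@]2(C1)C(C)=CC(=O)[C@@H](OC(C)=O)[C@@H]2C | intermediate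
26 | (1S,3R,5S,9S,10R)-9-acetoxy-6,10-dimethyl-8-oxo-3-(prop-1-en-2-yl)spiro[4.5]dec-6-en-1-yl 3-methylbut-2-enoate (CNP0218315.1) | C=C(C)[C@H]1C[C@H](OC(=O)C=C(C)C)[C@]2(C1)C(C)=CC(=O)[C@@H](OC(C)=O)[C@@H]2C | target

Total step count: 20.
Longest linear sequence: 19 steps (steps 1–4 and 6–20 from 1); step 5 is a one-step side branch.

Steps most likely to fail

Step 16. Single-electron reduction of the enal may end in conjugate reduction or intermolecular coupling instead of ring closure, and the allylic ketyl may lose the Z geometry that closure needs. The fallback sets out from 21 and returns at 22. Double Wittig methylenation of both formyl groups (Ph3P=CH2, THF, −78 → 0 °C) would give the triene in which each CHO of 21 has become a vinyl group, with all stereocentres and the Z C6=C7 bond unchanged, F1. Ring-closing metathesis with second-generation Grubbs catalyst (CH2Cl2, 40 °C) would join C8 and C9 with loss of ethene, the isopropenyl group and the trisubstituted C6=C7 bond staying out of the reaction, to give the spiro cyclohexa-6,8-diene silyl ether F2. OsO4 (cat.) with N-methylmorpholine N-oxide should then dihydroxylate the less substituted end of the conjugated diene (C8=C9) from the face opposite the C10 methyl and give 22.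

Step 6. O-alkylation or E2 elimination of the triflate may outrun C-alkylation at the hindered carbon, and facial selectivity at C5 may be low because the isopropenyl group is 1,3 to the reacting carbon. The fallback sets out from 6 and returns at 11. Alkylation of 6 with the primary electrophile methyl bromoacetate (K2CO3, acetone) would give methyl (1R,4R)-1-(2-methoxy-2-oxoethyl)-2-oxo-4-(prop-1-en-2-yl)cyclopentane-1-carboxylate F3. Zn(BH4)2 reduction and lactonisation under the conditions of step 7 would give the cis-fused lactone lacking the C10 methyl, methyl (3aR,5R,6aS)-2-oxo-5-(prop-1-en-2-yl)hexahydro-2H-cyclopenta[b]furan-3a(3H)-carboxylate F4. LDA then MeI (THF, −78 °C) should methylate the lactone enolate on the convex face and give the C10 epimer of 11, the (3S,3aR,5R,6aS) lactone F5. A second enolisation (LDA, −78 °C) and kinetic protonation on the same convex face with 2,6-di-tert-butylphenol would turn the methyl to the concave face and give 11.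

Step 11. The lactol–hydroxy aldehyde equilibrium lies on the closed side and the open aldehyde is neopentyl, so the homologation may stall at low conversion. The fallback sets out from 16 and returns at 18. Wittig reaction of 16 with Ph3P=CHCl (from (chloromethyl)triphenylphosphonium chloride and NaN(SiMe3)2, THF, 0 °C → rt) would give the chloroalkene alcohol (2R)-2-[(1S,2S,4R)-2-[(tert-butyldimethylsilyl)oxy]-1-(2-chloroethenyl)-4-(prop-1-en-2-yl)cyclopentyl]propan-1-ol, E/Z mixture, F6. n-BuLi (3.2 equiv, THF, −78 → 0 °C) would eliminate HCl and leave the lithium acetylide alkoxide, which ClCO2Me converts directly into 18.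

Further compounds
F1 | step 16 | tert-butyldimethylsilyl ether of the triene: 21 with both formyl groups replaced by vinyl groups (Z C6=C7, stereocentres as in 21) | C=C(C)[C@H]1C[C@H](O[Si](C)(C)C(C)(C)C)[C@]([C@@H](C)C=C)(C1)/C(C)=C\C=C
F2 | step 16 | 1-[(tert-butyldimethylsilyl)oxy]-6,10-dimethyl-3-(prop-1-en-2-yl)spiro[4.5]deca-6,8-diene (stereocentres as in 22) | C=C(C)[C@H]1C[C@H](O[Si](C)(C)C(C)(C)C)[C@]2(C1)C(C)=CC=C[C@@H]2C
F3 | step 6 | methyl (1R,4R)-1-(2-methoxy-2-oxoethyl)-2-oxo-4-(prop-1-en-2-yl)cyclopentane-1-carboxylate | C=C(C)[C@H]1CC(=O)[C@](CC(=O)OC)(C1)C(=O)OC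
F4 | step 6 | methyl (3aR,5R,6aS)-2-oxo-5-(prop-1-en-2-yl)hexahydro-2H-cyclopenta[b]furan-3a(3H)-carboxylate | C=C(C)[C@H]1C[C@@H]2OC(=O)C[C@@]2(C1)C(=O)OC
F5 | step 6 | methyl (3S,3aR,5R,6aS)-3-methyl-2-oxo-5-(prop-1-en-2-yl)hexahydro-2H-cyclopenta[b]furan-3a(3H)-carboxylate (C10 epimer of 11) | C=C(C)[C@H]1C[C@@H]2OC(=O)[C@@H](C)[C@@]2(C1)C(=O)OC
F6 | step 11 | (2R)-2-[(1S,2S,4R)-2-[(tert-butyldimethylsilyl)oxy]-1-(2-chloroethenyl)-4-(prop-1-en-2-yl)cyclopentyl]propan-1-ol (E/Z mixture) | C=C(C)[C@H]1C[C@H](O[Si](C)(C)C(C)(C)C)[C@]([C@@H](C)CO)(C1)C=CCl
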